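The disconnection on which everything rests opens the 2,2-dimethyl-2H-pyran ring (chromene numbering) at O1–C2 and at C4–C4a, leading back to a fully assembled, prenylated 2-hydroxybenzil and 3-methylbut-2-enal. In one operation the enal is joined to C4a, the only unsubstituted carbon of ring A, and the resulting ortho-quinone methide (a 1-oxatriene) closes by oxa-6π electrocyclization, forming O1–C2. The feature exploited is that C4a sits between C5–OMe and C8a–OH: only the C8a oxygen can become the oxatriene carbonyl, so one chromene alone can form. The benzil precursor comes in three steps: Friedel–Crafts acylation, methylene oxidation to the 1,2-dione before any olefin is present, then C-prenylation.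

Key step: step 4

Remark on the chemistry: the target has no stereocentre and no stereogenic double bond, so no stereocontrol is needed. Ring A is the benzene ring of the chromene and ring B the 4-hydroxyphenyl ring. In the open-chain precursors ring A is numbered from the acyl-bearing carbon (C1), so their C3 and C5 become C8 and C4a of the target. The four building blocks are assumed to be commercial.

Step 1
Reactants: 1 5-methoxyresorcinol (5-methoxybenzene-1,3-diol); 2 4-hydroxyphenylacetic acid
Product: 3 1-(2,4-dihydroxy-6-methoxyphenyl)-2-(4-hydroxyphenyl)ethan-1-one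
Conditions: BF3·OEt2 (neat, as solvent), 85 °C; aq. NaOAc work-up; chromatography to remove the isomer acylated between the two hydroxyls
Reagents that add atoms: none
Why: Friedel–Crafts acylation by the BF3-activated acid, in which attack at C4 of 1 (para to one hydroxyl, ortho to OMe, two equivalent sites) should dominate over C2, and the BF2-chelated ketone formed is deactivated against a second acylation.

Step 2
Reactants: 3 1-(2,4-dihydroxy-6-methoxyphenyl)-2-(4-hydroxyphenyl)ethan-1-one
Product: 4 1-(2,4-dihydroxy-6-methoxyphenyl)-2-(4-hydroxyphenyl)ethane-1,2-dione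
Conditions: SeO2 (1.3 equiv), 1,4-dioxane/H2O, reflux; filtration from selenium
Reagents that add atoms: selenium dioxide, O=[Se]=O
Why: Riley oxidation of the methylene group, which is activated by both the ketone and ring B, should give the 1,2-dione, and it is run at this stage because no olefin is yet present to undergo allylic oxidation.

Step 3
Reactants: 4 1-(2,4-dihydroxy-6-methoxyphenyl)-2-(4-hydroxyphenyl)ethane-1,2-dione; 5 2-methylbut-3-en-2-ol
Product: 6 1-[2,4-dihydroxy-6-methoxy-3-(3-methylbut-2-en-1-yl)phenyl]-2-(4-hydroxyphenyl)ethane-1,2-dione
Conditions: 5 (1.2 equiv), BF3·OEt2 (0.5 equiv), 1,4-dioxane, rt; quenched at partial conversion, unreacted 4 recycled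
Reagents that add atoms: none
Why: Friedel–Crafts C-prenylation, in which BF3 ionizes 5 to the 1,1-dimethylallyl cation and ring A, far more nucleophilic than the para-acylphenol ring B, traps it at the primary terminus, with C3 (flanked by the two free hydroxyls) expected to be preferred over C5 as in the 6-prenylation of 5,7-dihydroxyflavonoids.

Step 4
Reactants: 6 1-[2,4-dihydroxy-6-methoxy-3-(3-methylbut-2-en-1-yl)phenyl]-2-(4-hydroxyphenyl)ethane-1,2-dione; 7 3-methylbut-2-enal
Product: 10 derrisdione A, via benzylic carbinol 8 (not isolated), via ortho-quinone methide 9 (not isolated)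
Conditions: 7 (3 equiv), pyridine, 120 °C, sealed tube, argon
Reagents that add atoms: none
Why: Pyridine ionizes the C4–OH of 6 (para to the ketone, the future O1), and the phenoxide adds through C5, its only unsubstituted ortho carbon (the future C4a), to the aldehyde of 7 to give carbinol 8; loss of water gives the ortho-quinone methide 9, a 1-oxatriene (O=C8a–C4a=C4–C3=C2), which closes by a thermally allowed disrotatory oxa-6π electrocyclization that forms the O1–C2 bond and restores the aromaticity of ring A. The closest known reaction type is the pyridine-mediated condensation of acylresorcinols and acylphloroglucinols with 3-methylbut-2-enal or citral to 2H-chromenes (aldol-type addition, dehydration, oxa-6π electrocyclization; a formal [3+3] annulation). The one new ring, the 2H-pyran, therefore closes by 6π electrocyclization of the isomer of 9 that has the vinyl group cis to the C8a carbonyl, the other isomer equilibrating through reversible re-addition of water. No stereocentre is formed, because C2 carries two methyl groups. The step needs regioselectivity, secured because C4a is the last free carbon of ring A and is flanked by C5–OMe, which cannot become the oxatriene carbonyl, and by the free C8a–OH, so only one closure is possible; it also needs chemoselectivity, secured because ring B is a para-acylphenol of far lower carbon nucleophilicity, the hydrogen-bonded C7–OH has no free ortho carbon, and the 1,2-dione is non-enolizable and does not condense with a tertiary amine.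

Compound list
1 | 5-methoxyresorcinol (5-methoxybenzene-1,3-diol) | COc1cc(O)cc(O)c1 | starting material
2 | 4-hydroxyphenylacetic acid | OC(=O)Cc1ccc(O)cc1 | starting material
3 | 1-(2,4-dihydroxy-6-methoxyphenyl)-2-(4-hydroxyphenyl)ethan-1-one | COc1cc(O)cc(O)c1C(=O)Cc1ccc(O)cc1 | intermediate
4 | 1-(2,4-dihydroxy-6-methoxyphenyl)-2-(4-hydroxyphenyl)ethane-1,2-dione | COc1cc(O)cc(O)c1C(=O)C(=O)c1ccc(O)cc1 | intermediate
5 | 2-methylbut-3-en-2-ol | CC(C)(O)C=C | starting material
6 | 1-[2,4-dihydroxy-6-methoxy-3-(3-methylbut-2-en-1-yl)phenyl]-2-(4-hydroxyphenyl)ethane-1,2-dione | COc1cc(O)c(CC=C(C)C)c(O)c1C(=O)C(=O)c1ccc(O)cc1 | intermediate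
7 | 3-methylbut-2-enal | CC(C)=CC=O | starting material
8 | benzylic carbinol, racemic: 1-[2,4-dihydroxy-5-(1-hydroxy-3-methylbut-2-en-1-yl)-6-methoxy-3-(3-methylbut-2-en-1-yl)phenyl]-2-(4-hydroxyphenyl)ethane-1,2-dione | COc1c(C(O)C=C(C)C)c(O)c(CC=C(C)C)c(O)c1C(=O)C(=O)c1ccc(O)cc1 | intermediate
9 | ortho-quinone methide: 1-[(3Z)-6-hydroxy-2-methoxy-3-(3-methylbut-2-en-1-ylidene)-5-(3-methylbut-2-en-1-yl)-4-oxocyclohexa-1,5-dien-1-yl]-2-(4-hydroxyphenyl)ethane-1,2-dione | COC1=C(C(=O)C(=O)c2ccc(O)cc2)C(O)=C(CC=C(C)C)C(=O)/C1=C\C=C(C)C | intermediate
10 | derrisdione A: 1-[7-hydroxy-5-methoxy-2,2-dimethyl-8-(3-methylbut-2-en-1-yl)-2H-chromen-6-yl]-2-(4-hydroxyphenyl)ethane-1,2-dione | COc1c2c(c(CC=C(C)C)c(O)c1C(=O)C(=O)c1ccc(O)cc1)OC(C)(C)C=C2 | target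

Total step count: 4. Longest linear sequence: 4 steps (1 → 3 → 4 → 6 → 10).

Steps most likely to fail

Step 3. The allyl cation may be captured at C5 as well as at C3, a second prenyl group may enter, and the acid may close the new prenyl group onto a neighbouring hydroxyl to give a chroman. The fallback moves the prenylation one stage earlier, changes it to a phenoxide C-alkylation, and replaces the oxidation by an olefin-tolerant aerobic one. Setting out from 3, 1-bromo-3-methylbut-2-ene (CC(C)=CCBr) with aqueous KOH (1 equiv, 0 °C) should ionize only the ring A C4–OH, the one strongly acidic phenol at this oxidation level. Alkylation at the carbon flanked by both ring A oxygens should then give 1-[2,4-dihydroxy-6-methoxy-3-(3-methylbut-2-en-1-yl)phenyl]-2-(4-hydroxyphenyl)ethan-1-one F1. Base-mediated autoxidation of the benzylic methylene of F1 (DABCO, air, DMF, 90 °C), which should leave the trisubstituted olefin untouched, returns to the route at 6.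

Step 4. Carbon–carbon bond formation at C4a, which is flanked on both sides and belongs to a ketone-stabilized phenoxide, may be slower than self-condensation of the enal or slow degradation of the 1,2-dione in hot pyridine. The fallback replaces base-mediated intermolecular addition by a boron-templated, intramolecular ortho-hydroxyalkylation. Setting out from 6, PhB(OH)2 (1 equiv), 7 and catalytic propanoic acid in refluxing toluene with removal of water should give 1-[7-hydroxy-5-methoxy-4-(2-methylprop-1-en-1-yl)-8-(3-methylbut-2-en-1-yl)-2-phenyl-4H-1,3,2-benzodioxaborin-6-yl]-2-(4-hydroxyphenyl)ethane-1,2-dione F2. On continued heating F2 should lose the boron unit by cycloreversion to the same ortho-quinone methide 9, which electrocyclizes, so the fallback returns to the route at 10.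

Step 2. Electrophilic selenium species may attack or over-oxidize the unprotected, electron-rich ring A, and finely divided selenium may be hard to remove from a polyphenol. The fallback brings in the dione carbons at the benzoin oxidation level instead of oxidizing a methylene group. Setting out from 1, Friedel–Crafts hydroxyalkylation with commercial 4-hydroxyphenylglyoxal hydrate (OC(O)C(=O)c1ccc(O)cc1) in aqueous ethanol with catalytic K2CO3 at rt under argon should give 2-(2,4-dihydroxy-6-methoxyphenyl)-2-hydroxy-1-(4-hydroxyphenyl)ethan-1-one F3. Mild aerobic oxidation of F3 (catalytic Cu(OAc)2, air, aqueous AcOH, 60 °C) returns to the route at 4.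

Further compounds
F1 | step 3 | 1-[2,4-dihydroxy-6-methoxy-3-(3-methylbut-2-en-1-yl)phenyl]-2-(4-hydroxyphenyl)ethan-1-one | COc1cc(O)c(CC=C(C)C)c(O)c1C(=O)Cc1ccc(O)cc1
F2 | step 4 | 1-[7-hydroxy-5-methoxy-4-(2-methylprop-1-en-1-yl)-8-(3-methylbut-2-en-1-yl)-2-phenyl-4H-1,3,2-benzodioxaborin-6-yl]-2-(4-hydroxyphenyl)ethane-1,2-dione (racemic) | COc1c2c(c(CC=C(C)C)c(O)c1C(=O)C(=O)c1ccc(O)cc1)OB(c1ccccc1)OC2C=C(C)C
F3 | step 2 | 2-(2,4-dihydroxy-6-methoxyphenyl)-2-hydroxy-1-(4-hydroxyphenyl)ethan-1-one (racemic) | COc1cc(O)cc(O)c1C(O)C(=O)c1ccc(O)cc1
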